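I will count turnovers and leave the rate equations unintegrated. You asked for a quick number on this flask:

substrate 0.020 M (fed, over 2.0 min); coupling partner 1.20 equiv; free catalyst 0.19 mol%; time 25 h

    coupling partner + free catalyst → catalyst intermediate A (k1 = 2.3 × 10⁵ /M/min)
    catalyst intermediate A ⇌ catalyst intermediate B (K2 = 1.8, k2 = 23 /min)
    substrate + catalyst intermediate B ⇌ catalyst intermediate C (K3 = 29 /M, k3 = 2100 /M/min)
    catalyst intermediate C → free catalyst + target (k4 = 72 /min)
    coupling partner + target → over-reaction product (k5 = 2.4 /M/min)

1. how much target there is at 25 h, in percent of the substrate charged
2. how much over-reaction product there is at 25 h, in percent of the substrate charged

Each catalyst has 632 coupling partners to spend, and I call this ratio of charges the turnover budget. One turn spends one coupling partner in step 1. Each target lost to over-reaction product spends one more, with no turn. Converting the substrate takes 526 turns, and taking all of it on to over-reaction product costs 1050, which is more than the budget. So the budget can end the run with substrate unconverted. Target plus twice the over-reaction product then equals 1.20 equiv, and over-reaction product stays within 60.0%.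

That is one line, and the split needs a race. I sum the forward waits and double them for the ways back, so one turn takes about 0.162 min. Spent on turns at that pace, the budget lasts about 1.71 h, which is shorter than the 25 h asked. Target is lost at k5·c(coupling partner), which is 0.0288 /min with c(coupling partner) at half its charge. Against the turn rate, I estimate that target levels near 40.6%. I commit to that, and the budget line then gives 39.7% over-reaction product.

Your forecast gives target 42% (34% to 50%) and over-reaction product 38% (31% to 45%), holding that “over-reaction keeps pace with target formation”. That is more target and less over-reaction product than mine, and it spends 621 of the budget.

The simulation gives target 44.6% and over-reaction product 37.7%. At 0.566 h in this flask, coupling partner has a half-life of 0.67 h by step 1 and 1.1 h by over-reaction, so step 1 takes it faster. The two paths spend 433 and 198, together 632, and coupling partner, the limiting reagent here, stands at 0% at 25.0 h. A neighbouring flask, the same but with 4.80 equiv of coupling partner, has a budget of 2526. Paying 1050 to take all its substrate on to over-reaction product leaves 58.3% of its coupling partner. That flask keeps 58% of its coupling partner, with over-reaction product at 100%.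

The constants used here stand for no real mixture; what happens was integrated by code.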